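## Structural features

The target 9 is a 1H-pyrrole in which every ring carbon is substituted. C2 and C5 each carry a 3,5-dibromo-4-hydroxybenzoyl group, C3 and C4 each carry a 3,5-dibromo-4-hydroxyphenyl group, and N1 carries only hydrogen. The molecule is twofold symmetric about the axis through N1 and the midpoint of the C3–C4 bond, and it has no stereocentre and no sp3 carbon, so the problem is one of connectivity and substitution pattern only. All four arenes show the same 2,6-dibromophenol pattern: the bromines sit only ortho to OH, and the para position is taken by the bond to the core. The fragile elements are the eight aryl C–Br bonds (incompatible with organometallic reagents, zerovalent palladium and reducing metals) and the four acidic bromophenols; the diaryl ketones are vinylogous amides of the pyrrole nitrogen and are comparatively robust. The real difficulty is the crowded tetrasubstituted pyrrole core, where each α-carbon bears an aroyl group directly beside a β-aryl group, so stepwise substitution of a preformed pyrrole has to fight both deactivation by the first acyl group and steric shielding. The key step exploits the fact that C3 and C4 map onto the two carbonyl carbons of a symmetrical 1,2-diaryl-1,2-dione, while C2 and C5 each lie between N1 and an exocyclic aroyl C=O that can acidify a methylene group. The ring bonds C2–C3 and C4–C5 can therefore both be made as aldol condensations, with N1 already bonded to C2 and C5.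

## Logic of the disconnections

9 to 8. The eight aryl C–Br bonds are cut together. Each bromine is ortho to a phenolic OH whose para position is blocked, and the pyrrole has no free carbon, so electrophilic bromination can only go where 9 has bromine. The cut removes all halogen from the earlier steps, so base, Lewis acid and protic acid can be used there freely. The forward step must be exhaustive (eight substitutions) and must avoid ipso attack at the acyl-bearing and pyrrolyl-bearing carbons.

8 to 7. The four phenolic O–H bonds are traced back to O–CH3 bonds. Free phenols would be deprotonated under the basic key step, and the phenoxides would suppress both the electrophilicity of 4 and the α-CH2 acidity of 3. Methyl ethers are inert there and arrive with the commercial building blocks. The forward step is a fourfold ether cleavage that must tolerate two diaryl ketones and the N–H.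

7 to 6. The N1–H bond is traced back to an N1–CH2Ar bond (Ar = 2,4-dimethoxyphenyl). A substituent on nitrogen is needed because a secondary bis(α-keto)amine would self-condense and could attack 4 through nitrogen. The electron-rich benzyl group is chosen because the 2,5-diacylpyrrole of 6 is a good leaving group under acid. The forward step must ionise this one bond without benzylating the four anisyl rings.

6 to 3 and 4 (through 5). The key cut severs the ring bonds C2–C3 and C4–C5 and leaves both C–N bonds intact. C3 and C4 become the two carbonyl carbons of 4; C2 and C5 become the two methylene carbons of 3, each acidified by the aroyl group that ends as the 2- or 5-substituent. Both fragments are twofold symmetric, so no regiochemical question arises. All four arenes and both ketones arrive at their final oxidation level, and water is the only by-product. The forward step needs two aldol additions and two dehydrations in one flask, with cross-condensation beating self-condensation of 3 and base-induced degradation of 4.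

3 to 1 and 2. The two N–CH2 bonds are cut, an amine alkylation with an α-bromoketone. This reduces 3 to two commercial compounds. The forward step must stop at the tertiary amine.

## Other disconnections considered

Alternative 1: (the first that comes to mind) Cut the two exocyclic bonds C2–C(=O) and C5–C(=O). The forward key step would be a twofold Friedel–Crafts acylation of 3,4-bis(4-methoxyphenyl)-1H-pyrrole A1 with a para-methoxybenzoyl electrophile to give 7. The chosen plan is preferred on three grounds:
- A1 is not commercial and would need its own preparation of three or more steps (halogenation of an N-protected pyrrole, twofold cross-coupling, deprotection), against one step for 3.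
- α-Unsubstituted 3,4-diarylpyrroles are sensitive to acid and air.
- After the first acylation the pyrrole is deactivated and the remaining α-position is flanked by an aryl group. The second acylation would need forcing Lewis-acid conditions, under which the anisyl rings (open ortho to OMe) and the methyl ethers become competing reaction sites.

The chosen plan never performs electrophilic substitution on the pyrrole; both carbonyls come inside 3.

Alternative 2: Cut C3–C4 together with N1–C2 and N1–C5, following the presumed biosynthesis from two aryl-C3 units. The forward key step would be oxidative enolate dimerisation of 1,3-bis(4-methoxyphenyl)propane-1,2-dione A2 at its benzylic carbon to the tetraketone A3, then Paal–Knorr condensation with an ammonia source to give 7. The chosen plan is preferred on three grounds: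
- A2 is not commercial and needs two to three steps.
- A2 is largely enolised, and oxidative coupling of such enols is expected to compete with C–O coupling and with over-oxidation to a 1,2,3-tricarbonyl compound.
- A3 has four electrophilic carbonyls. Ammonia can bridge the 1,4-related inner pair (the pyrrole) or a 1,5-related outer/inner pair (a pyridin-3-ol), so ring size is not secured by structure.

In the chosen plan nitrogen is already bonded to both α-carbons, so only a five-membered ring can close, and no oxidant is needed.

Alternative 3: Cut the pyrrole back to a 1,2-diazine that carries one extra nitrogen. The forward key steps would be an inverse-electron-demand Diels–Alder reaction of 3,6-bis(4-methoxybenzoyl)-1,2,4,5-tetrazine A4 with the symmetrical diarylalkyne, loss of N2 to give pyridazine A5, and reductive ring contraction (Zn, AcOH) to 7. The chosen plan is preferred on three grounds: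
- A4 is not an established reagent, and its ketone groups on the strongly electron-poor tetrazine are expected to be prone to hydration and nucleophilic degradation.
- Diarylalkynes are sluggish dienophiles.
- The dissolving-metal conditions of the ring contraction are expected to attack the diaryl ketones of A5 (reduction to carbinols or pinacol coupling), so chemoselectivity is not secured.

The chosen plan has no redox step and reaches 7 in fewer operations.

Key step: step 2

Remarks: compounds 1, 2 and 4 are taken as commercially available. Intermediate 5 should form as a mixture of diastereomers; its four stereocentres all become sp2 in 6, so no configuration is assigned.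

## Route

Step 1
Reactants: 1 (2,4-dimethoxyphenyl)methanamine (2,4-dimethoxybenzylamine); 2 α-bromo-4-methoxyacetophenone [2-bromo-1-(4-methoxyphenyl)ethan-1-one] (2.05 equiv)
Product: 3 N,N-bis[2-(4-methoxyphenyl)-2-oxoethyl]-2,4-dimethoxybenzylamine
Conditions: K2CO3 (2.5 equiv), MeCN, 0 °C to rt
Reagents that add atoms: none
Why: Two successive SN2 displacements of bromide at the activated α-carbon of the bromoketone (N-alkylation of a primary amine); the tertiary bis(phenacyl)amine is hindered and inductively deactivated, so quaternisation should be slow, and the carbonate only scavenges HBr.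

Step 2
Reactants: 3 N,N-bis[2-(4-methoxyphenyl)-2-oxoethyl]-2,4-dimethoxybenzylamine; 4 anisil [1,2-bis(4-methoxyphenyl)ethane-1,2-dione]
Product: 6 [1-(2,4-dimethoxybenzyl)-3,4-bis(4-methoxyphenyl)-1H-pyrrole-2,5-diyl]bis[(4-methoxyphenyl)methanone], via bis-aldol pyrrolidine-3,4-diol 5 (not isolated)
Conditions: NaOMe (0.5 equiv), MeOH/THF, 3 Å molecular sieves, 65 °C
Reagents that add atoms: none
Why: Methoxide reversibly forms the enolate of one phenacyl arm of 3, which adds to a carbonyl of 4; the enolate of the second arm then adds intramolecularly to the remaining carbonyl to give diol 5, and two E1cB losses of hydroxide, each from a carbon β to an aroyl C=O, deliver the aromatic pyrrole. The closest known reaction type is the Hinsberg condensation of 1,2-diketones with iminodiacetates or with bis(acylmethyl) sulfides, here run with a ketone-activated amine. The ring is closed at carbon: C2–C3 forms intermolecularly and C4–C5 closes the five-membered ring in a 5-(enolexo)-exo-trig aldol addition, both C–N bonds being present beforehand. The four stereocentres of 5 are of no consequence, because all become sp2 and the E1cB eliminations pass through planar enolates with no anti-periplanar requirement, so every diastereomer converges on 6. The selectivity needed is cross- over self-condensation: 4 is non-enolisable and its carbonyls, each activated by the neighbouring C=O, are the strongest electrophiles present, whereas 3 is the only enolisable partner and its own intramolecular aldol would give a strained azetidine that reverts. The tertiary nitrogen cannot form an imine with 4, and both partners are twofold symmetric, so only one constitution can result. All aldol steps are reversible but aromatisation to a pyrrole conjugated with two aroyl groups is not, which should drain the equilibria towards 6, while the sieves keep hydroxide, and with it benzilic acid rearrangement of 4, to a minimum.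

Step 3
Reactants: 6 [1-(2,4-dimethoxybenzyl)-3,4-bis(4-methoxyphenyl)-1H-pyrrole-2,5-diyl]bis[(4-methoxyphenyl)methanone]
Product: 7 [3,4-bis(4-methoxyphenyl)-1H-pyrrole-2,5-diyl]bis[(4-methoxyphenyl)methanone]
Conditions: TFA, 1,3-dimethoxybenzene (5 equiv), 60 °C
Reagents that add atoms: none
Why: Acidolysis of an N-benzyl-type protecting group: protonation of an aroyl oxygen makes the 2,5-diacylpyrrole an imide-like leaving group, the stabilised 2,4-dimethoxybenzyl cation departs (SN1) and is trapped irreversibly by the far more nucleophilic 1,3-dimethoxybenzene in a Friedel–Crafts alkylation; aryl methyl ethers and diaryl ketones are stable to TFA.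

Step 4
Reactants: 7 [3,4-bis(4-methoxyphenyl)-1H-pyrrole-2,5-diyl]bis[(4-methoxyphenyl)methanone]
Product: 8 [3,4-bis(4-hydroxyphenyl)-1H-pyrrole-2,5-diyl]bis[(4-hydroxyphenyl)methanone]
Conditions: BBr3 (10 equiv), CH2Cl2, −78 °C to rt; then MeOH, H2O
Reagents that add atoms: none
Why: Standard BBr3 cleavage of aryl methyl ethers: complexation at each ether oxygen, SN2 attack of bromide on the methyl group and hydrolysis of the aryloxyboranes on work-up; the ketones and the pyrrole N–H are only complexed reversibly, hence the excess.

Step 5
Reactants: 8 [3,4-bis(4-hydroxyphenyl)-1H-pyrrole-2,5-diyl]bis[(4-hydroxyphenyl)methanone]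
Product: 9 [3,4-bis(3,5-dibromo-4-hydroxyphenyl)-1H-pyrrole-2,5-diyl]bis[(3,5-dibromo-4-hydroxyphenyl)methanone] (target)
Conditions: Br2 (8.8 equiv), AcOH, rt to 40 °C
Reagents that add atoms: bromine, BrBr
Why: Electrophilic aromatic bromination of para-substituted phenols: in each ring the two positions ortho to OH are the only activated open sites (in the benzoyl rings they are also meta to the acyl group, so the directing effects agree), the para positions and every pyrrole carbon are blocked, and eight substitutions should therefore give 9 and no regioisomer.

## Compound list

1 | (2,4-dimethoxyphenyl)methanamine | COc1ccc(CN)c(OC)c1 | starting material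
2 | 2-bromo-1-(4-methoxyphenyl)ethan-1-one | COc1ccc(cc1)C(=O)CBr | starting material
3 | 2,2'-{[(2,4-dimethoxyphenyl)methyl]azanediyl}bis[1-(4-methoxyphenyl)ethan-1-one] | COc1ccc(CN(CC(=O)c2ccc(OC)cc2)CC(=O)c2ccc(OC)cc2)c(OC)c1 | intermediate
4 | 1,2-bis(4-methoxyphenyl)ethane-1,2-dione | COc1ccc(cc1)C(=O)C(=O)c1ccc(OC)cc1 | starting material
5 | [1-(2,4-dimethoxybenzyl)-3,4-dihydroxy-3,4-bis(4-methoxyphenyl)pyrrolidine-2,5-diyl]bis[(4-methoxyphenyl)methanone] (mixture of diastereomers, configuration not controlled) | COc1ccc(CN2C(C(=O)c3ccc(OC)cc3)C(O)(c3ccc(OC)cc3)C(O)(c3ccc(OC)cc3)C2C(=O)c2ccc(OC)cc2)c(OC)c1 | intermediate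
6 | [1-(2,4-dimethoxybenzyl)-3,4-bis(4-methoxyphenyl)-1H-pyrrole-2,5-diyl]bis[(4-methoxyphenyl)methanone] | COc1ccc(Cn2c(C(=O)c3ccc(OC)cc3)c(-c3ccc(OC)cc3)c(-c3ccc(OC)cc3)c2C(=O)c2ccc(OC)cc2)c(OC)c1 | intermediate
7 | [3,4-bis(4-methoxyphenyl)-1H-pyrrole-2,5-diyl]bis[(4-methoxyphenyl)methanone] | COc1ccc(cc1)C(=O)c1[nH]c(C(=O)c2ccc(OC)cc2)c(-c2ccc(OC)cc2)c1-c1ccc(OC)cc1 | intermediate
8 | [3,4-bis(4-hydroxyphenyl)-1H-pyrrole-2,5-diyl]bis[(4-hydroxyphenyl)methanone] | Oc1ccc(cc1)C(=O)c1[nH]c(C(=O)c2ccc(O)cc2)c(-c2ccc(O)cc2)c1-c1ccc(O)cc1 | intermediate
9 | [3,4-bis(3,5-dibromo-4-hydroxyphenyl)-1H-pyrrole-2,5-diyl]bis[(3,5-dibromo-4-hydroxyphenyl)methanone] | O=C(c1cc(Br)c(O)c(Br)c1)c1[nH]c(C(=O)c2cc(Br)c(O)c(Br)c2)c(-c2cc(Br)c(O)c(Br)c2)c1-c1cc(Br)c(O)c(Br)c1 | target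

## Step count and least certain steps

Total step count: 5. Longest linear sequence: 5 steps (1 and 2 to 3, then 6, 7, 8, 9); compound 4 enters in step 2.

**Step 2 (key step).**
- Most likely failure: the reversible aldol additions return to the components (retro-aldol) faster than the dehydrations proceed, while alkoxide or adventitious hydroxide consumes 4 by benzilic rearrangement or acyl cleavage. The ketone enolate of 3 gives a less favourable aldol equilibrium than an ester enolate, and the para-methoxy groups lower the electrophilicity of 4.
- Fallback (sets out from 4, returns at 7, bypassing 6 and step 3): 4 is condensed in the classical ester Hinsberg manner with diethyl N-acetyliminodiacetate F1 (from commercial diethyl iminodiacetate and acetic anhydride) under NaOEt in EtOH, and the crude product is saponified with aqueous NaOH to 3,4-bis(4-methoxyphenyl)-1H-pyrrole-2,5-dicarboxylic acid F2. The N-acetyl group should be lost under the alkoxide conditions once the pyrrole has formed. F2 is coupled with N,O-dimethylhydroxylamine hydrochloride (1,1'-carbonyldiimidazole) to the bis(N-methoxy-N-methylamide) F3. F3 is then treated with excess 4-methoxyphenylmagnesium bromide in THF (the first equivalent removes the N–H proton) in a Weinreb ketone synthesis that should give 7.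

**Step 1.**
- Most likely failure: over-alkylation to the quaternary ammonium salt, or condensation of amine nitrogen with the ketone carbonyl of 2 or of the mono-alkylated intermediate, because the electrophile carries a reactive ketone beside the halide.
- Fallback (sets out from 1, returns at 3): 1 is alkylated twice with commercial 2-chloro-N-methoxy-N-methylacetamide (K2CO3, catalytic NaI, MeCN) to 2,2'-{[(2,4-dimethoxyphenyl)methyl]azanediyl}bis(N-methoxy-N-methylacetamide) F4, whose amide carbonyls neither condense with amines nor enolise readily. Addition of 4-methoxyphenylmagnesium bromide (2.2 equiv, THF, 0 °C) should then give 3 through the stable magnesium chelates.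

**Step 3.**
- Most likely failure: incomplete ionisation of the N–CH2 bond, since the leaving group is a weakly basic pyrrole nitrogen shielded by two aroyl groups. If forcing acid is needed, the benzylic cation could alkylate the electron-rich 3,4-anisyl rings despite the scavenger.
- Fallback (sets out from 4, returns at 7): the nitrogen substituent is made traceless. Commercial N-(tert-butoxycarbonyl)iminodiacetic acid is converted (1,1'-carbonyldiimidazole, N,O-dimethylhydroxylamine hydrochloride) into tert-butyl bis{2-[methoxy(methyl)amino]-2-oxoethyl}carbamate F5. 4-Methoxyphenylmagnesium bromide gives tert-butyl bis[2-(4-methoxyphenyl)-2-oxoethyl]carbamate F6. Hinsberg condensation of F6 with 4 (NaOMe, MeOH) should pass through tert-butyl 2,5-bis(4-methoxybenzoyl)-3,4-bis(4-methoxyphenyl)-1H-pyrrole-1-carboxylate F7, an N-acylpyrrole flanked by two aroyl groups that should be methanolysed in the same flask to 7.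

## Further compounds

F1 | step 2 | diethyl 2,2'-(acetylazanediyl)diacetate (diethyl N-acetyliminodiacetate) | CCOC(=O)CN(CC(=O)OCC)C(C)=O
F2 | step 2 | 3,4-bis(4-methoxyphenyl)-1H-pyrrole-2,5-dicarboxylic acid | COc1ccc(cc1)-c1c(C(O)=O)[nH]c(C(O)=O)c1-c1ccc(OC)cc1
F3 | step 2 | N2,N5-dimethoxy-3,4-bis(4-methoxyphenyl)-N2,N5-dimethyl-1H-pyrrole-2,5-dicarboxamide | COc1ccc(cc1)-c1c(C(=O)N(C)OC)[nH]c(C(=O)N(C)OC)c1-c1ccc(OC)cc1
F4 | step 1 | 2,2'-{[(2,4-dimethoxyphenyl)methyl]azanediyl}bis(N-methoxy-N-methylacetamide) | COc1ccc(CN(CC(=O)N(C)OC)CC(=O)N(C)OC)c(OC)c1
F5 | step 3 | tert-butyl bis{2-[methoxy(methyl)amino]-2-oxoethyl}carbamate | CON(C)C(=O)CN(CC(=O)N(C)OC)C(=O)OC(C)(C)C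
F6 | step 3 | tert-butyl bis[2-(4-methoxyphenyl)-2-oxoethyl]carbamate | COc1ccc(cc1)C(=O)CN(CC(=O)c1ccc(OC)cc1)C(=O)OC(C)(C)C
F7 | step 3 | tert-butyl 2,5-bis(4-methoxybenzoyl)-3,4-bis(4-methoxyphenyl)-1H-pyrrole-1-carboxylate | COc1ccc(cc1)C(=O)c1c(-c2ccc(OC)cc2)c(-c2ccc(OC)cc2)c(C(=O)c2ccc(OC)cc2)n1C(=O)OC(C)(C)C
A1 | alternative 1 | 3,4-bis(4-methoxyphenyl)-1H-pyrrole | COc1ccc(cc1)-c1c[nH]cc1-c1ccc(OC)cc1
A2 | alternative 2 | 1,3-bis(4-methoxyphenyl)propane-1,2-dione | COc1ccc(CC(=O)C(=O)c2ccc(OC)cc2)cc1
A3 | alternative 2 | 1,3,4,6-tetrakis(4-methoxyphenyl)hexane-1,2,5,6-tetrone (mixture of meso and racemic forms) | COc1ccc(cc1)C(=O)C(=O)C(c1ccc(OC)cc1)C(c1ccc(OC)cc1)C(=O)C(=O)c1ccc(OC)cc1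
A4 | alternative 3 | (1,2,4,5-tetrazine-3,6-diyl)bis[(4-methoxyphenyl)methanone] | COc1ccc(cc1)C(=O)c1nnc(nn1)C(=O)c1ccc(OC)cc1
A5 | alternative 3 | [4,5-bis(4-methoxyphenyl)pyridazine-3,6-diyl]bis[(4-methoxyphenyl)methanone] | COc1ccc(cc1)C(=O)c1nnc(C(=O)c2ccc(OC)cc2)c(-c2ccc(OC)cc2)c1-c1ccc(OC)cc1
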